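The synthesis rests on disconnecting ring B (C1' ether carbon, C2' OH, Br on C3', C5' and C6') at C6'. Its bromine is meta to the C2' hydroxyl and ortho to the C1' ether, out of reach of phenol-directed bromination, so C6' is inserted already brominated. Dibromocarbene adds to the aryl enol ether alkene of a cyclopentenone ethylene ketal that carries ring A as a 2-methoxyphenyl ether, and the dibromocyclopropane opens to a six-membered bromodiene, forming C1'–C6' and C5'–C6' in one operation. Aromatisation with dealkylation, then fourfold bromination ortho and para to both hydroxyls (C2 and C4 of ring A, C3' and C5'), completes the target.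

Key step: step 4

Remark: ring A is C1 (OH), C2 and C4 (Br), C6 (ether carbon); the spiro numbering of 7–11 maps onto ring B as C5→C2', C6→C1', C7 (the CBr of 11)→C6', C8→C5', C9→C4', C10→C3'.
Remark: the chiral intermediates 2, 4, 9 and 10 are racemic (stereo-SMILES show one enantiomer) and the target has no stereocentre.
Remark: acid is not expected to hydrolyse the dienone ketal 11 to a free phenol, because the ring-opened oxocarbenium ion is an O-alkylated arenium ion that loses a proton faster than it takes up water; 11 should therefore aromatise to the 2-hydroxyethyl aryl ether 12, and the dealkylation is planned to remove this group together with the methyl ether.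

Step 1
Reactants: 1 cyclopent-2-en-1-one
Product: 2 6-oxabicyclo[3.1.0]hexan-2-one (2,3-epoxycyclopentanone, racemic)
Conditions: 30% aq. H2O2, NaOH (cat.), MeOH, 0 °C
Reagents that add atoms: hydrogen peroxide, OO
Why: Weitz–Scheffer nucleophilic epoxidation, in which hydroperoxide adds to the β-carbon of the enone and the enolate closes onto oxygen, the two new stereocentres being cis by ring fusion (the only possible arrangement) and formed as a racemate.

Step 2
Reactants: 2 6-oxabicyclo[3.1.0]hexan-2-one, 3 guaiacol (2-methoxyphenol)
Product: 5 2-(2-methoxyphenoxy)cyclopent-2-en-1-one, via trans-hydroxy ketone 4 (not isolated)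
Conditions: KH (10 mol %), THF/DMPU, rt → 60 °C
Reagents that add atoms: none
Why: Phenoxide opening of an α,β-epoxy ketone with dehydration (a known route to 2-aryloxy enones), in which SN2 attack at the carbonyl-activated C2 with inversion gives the trans β-hydroxy ketone 4, whose C2–H is acidified by carbonyl and aryloxy groups so that hydroxide leaves by E1cB, erasing both stereocentres and regenerating the base.

Step 3
Reactants: 5 2-(2-methoxyphenoxy)cyclopent-2-en-1-one, 6 1,2-bis(trimethylsilyloxy)ethane
Product: 7 6-(2-methoxyphenoxy)-1,4-dioxaspiro[4.4]non-6-ene
Conditions: TMSOTf (5 mol %), CH2Cl2, −78 → −20 °C; pyridine quench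
Reagents that add atoms: none
Why: Noyori ketalisation, in which the silyl triflate activates the carbonyl at low temperature in an aprotic, water-free medium and formation of the Si–O–Si bond drives the exchange, conditions under which enones are ketalised without migration of the double bond and the aryl enol ether is not protonated.

Step 4
Reactants: 7 6-(2-methoxyphenoxy)-1,4-dioxaspiro[4.4]non-6-ene, 8 bromoform
Product: 11 7-bromo-6-(2-methoxyphenoxy)-1,4-dioxaspiro[4.5]deca-6,8-diene, via dibromocyclopropane adduct 9 (not isolated), via allylic bromide 10 (not isolated)
Conditions: KOtBu (4 equiv), pentane, −20 °C → rt; then THF, rt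
Reagents that add atoms: none
Why: α-Elimination of HBr from bromoform by tert-butoxide gives dibromocarbene, which cyclopropanates the only alkene of 7, an electron-rich aryl enol ether, to the cis-fused 6,6-dibromobicyclo[3.1.0]hexane 9. Departure of the endo bromide with concerted disrotatory cleavage of the former C6–C7 bond gives a 2-bromocyclohexenyl cation that is an aryloxy-stabilised oxocarbenium ion; it collapses to the allylic bromide 10, from which excess tert-butoxide removes HBr by E2 across C8–C9. The closest known reaction type is the dihalocarbene ring expansion of cyclic enol ethers and cyclopentenes to 2-halocyclohexenones, 2,3-dihalocyclohexenes and halodienes. The six-membered ring is closed by a [2+1] cycloaddition followed by a two-electron electrocyclic opening of the cyclopropane, which leaves the inserted CBr carbon bonded to C6 and C8 of 11, the future C1'–C6' and C5'–C6' bonds of ring B. No stereocentre remains in 11: the two of 9 are fixed cis by the ring fusion, the one of 10 is uncontrolled, all are racemic and all are destroyed. The step needs regiocontrol only in the elimination, and the substrate supplies it, because the charge is held at the oxygen-bearing carbon, the ketal carbon C5 has no hydrogen and only the C9 hydrogens are β to the allylic bromine, so the diene can form only as C6=C7–C8=C9.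

Step 5
Reactants: 11 7-bromo-6-(2-methoxyphenoxy)-1,4-dioxaspiro[4.5]deca-6,8-diene
Product: 13 3-bromo-2-(2-hydroxyphenoxy)phenol, via hydroxyethyl aryl ether 12 (not isolated)
Conditions: CSA (5 mol %), CH2Cl2, rt; then BBr3 (5 equiv), −78 °C → rt; H2O
Reagents that add atoms: none
Why: Dienone-ketal aromatisation followed by Lewis-acid ether dealkylation, in which acid opens the dioxolane to an O-alkylated arenium ion that loses the C10 proton irreversibly and leaves the ketal oxygen on ring B as a 2-hydroxyethyl ether, after which BBr3 cleaves both alkyl aryl ethers (methyl and 2-hydroxyethyl) by bromide attack at the alkyl carbon while the diaryl ether and the aryl bromide are inert.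

Step 6
Reactants: 13 3-bromo-2-(2-hydroxyphenoxy)phenol
Product: 14 3,4,6-tribromo-2-(3,5-dibromo-2-hydroxyphenoxy)phenol (CNP0163911.0)
Conditions: Br2 (4.05 equiv), NaOAc (4.5 equiv), AcOH, 10 °C → rt
Reagents that add atoms: bromine, BrBr
Why: Electrophilic aromatic bromination, in which each hydroxyl is the strongest donor on its ring and directs bromine to its free ortho and para positions (C2 and C4 in ring A, C3' and C5' in ring B), the ether oxygen shared by both rings is the weaker director, the acetate buffer keeps HBr from promoting bromine migration, and four equivalents stop the reaction at the pentabromide.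

Compound list
1 | cyclopent-2-en-1-one | O=C1C=CCC1 | starting material
2 | 6-oxabicyclo[3.1.0]hexan-2-one (2,3-epoxycyclopentanone), racemic | O=C1CC[C@@H]2O[C@H]12 | intermediate
3 | guaiacol (2-methoxyphenol) | COc1ccccc1O | starting material
4 | trans-3-hydroxy-2-(2-methoxyphenoxy)cyclopentan-1-one, racemic, not isolated | O=C1CC[C@H](O)[C@H]1Oc1ccccc1OC | intermediate
5 | 2-(2-methoxyphenoxy)cyclopent-2-en-1-one | COc1ccccc1OC1=CCCC1=O | intermediate
6 | 1,2-bis(trimethylsilyloxy)ethane | C[Si](C)(C)OCCO[Si](C)(C)C | starting material
7 | 6-(2-methoxyphenoxy)-1,4-dioxaspiro[4.4]non-6-ene | COc1ccccc1OC1=CCCC12OCCO2 | intermediate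
8 | bromoform | BrC(Br)Br | starting material
9 | 6,6-dibromo-1-(2-methoxyphenoxy)spiro[bicyclo[3.1.0]hexane-2,2'-[1,3]dioxolane], cis-fused, racemic, not isolated | COc1ccccc1O[C@]12[C@H](CCC13OCCO3)C2(Br)Br | intermediate
10 | 7,8-dibromo-6-(2-methoxyphenoxy)-1,4-dioxaspiro[4.5]dec-6-ene, racemic at C8, not isolated | COc1ccccc1OC1=C(Br)C(Br)CCC12OCCO2 | intermediate
11 | 7-bromo-6-(2-methoxyphenoxy)-1,4-dioxaspiro[4.5]deca-6,8-diene | COc1ccccc1OC1=C(Br)C=CCC12OCCO2 | intermediate
12 | 2-[3-bromo-2-(2-methoxyphenoxy)phenoxy]ethan-1-ol, not isolated | COc1ccccc1Oc1c(Br)cccc1OCCO | intermediate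
13 | 3-bromo-2-(2-hydroxyphenoxy)phenol | Oc1ccccc1Oc1c(O)cccc1Br | intermediate
14 | 3,4,6-tribromo-2-(3,5-dibromo-2-hydroxyphenoxy)phenol (CNP0163911.0) | Oc1c(Br)cc(Br)cc1Oc1c(O)c(Br)cc(Br)c1Br | target

Total step count: 6
Longest linear sequence: 6 steps (1 → 14)

Steps most likely to fail

Step 4. The carbene may add too slowly to an alkene that is inductively deactivated by the neighbouring ketal and crowded by the spiro ring and the ortho-substituted aryloxy group, so that it is lost to tert-butoxide. The ring-opened cation may also be trapped by tert-butoxide or by a ketal oxygen instead of eliminating. Premature base-induced aromatisation with opening of the dioxolane would only anticipate the first stage of step 5 and is harmless. The fallback uses known chemistry and builds ring B from a preformed bromoarene; it sets out from guaiacol 3 and returns at 13. Guaiacol displaces fluoride from commercial 3-bromo-2-fluorobenzaldehyde (O=Cc1cccc(Br)c1F) with K2CO3 in DMF at 100 °C (SNAr activated by the ortho formyl group) to give 3-bromo-2-(2-methoxyphenoxy)benzaldehyde F1. Baeyer–Villiger (Dakin-type) oxidation with mCPBA in CH2Cl2 should give 3-bromo-2-(2-methoxyphenoxy)phenyl formate F2. Hydrolysis with KOH in aqueous methanol and acidification should give 3-bromo-2-(2-methoxyphenoxy)phenol F3, and BBr3 in CH2Cl2 then removes the methyl group to deliver 13.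

Step 3. Lewis-acid-promoted conjugate addition of the silyl ether to the enone, or ionisation at the enol ether carbon with loss or migration of the aryloxy alkene, may outrun ketal formation at a carbonyl deactivated by conjugation. The fallback forms the enol ether C–O bond after the ketal is in place; it sets out from 1, returns at 7 and bypasses steps 1 and 2 as well. Cyclopentenone 1 is α-iodinated with I2 and pyridine (addition–elimination on the enone) to 2-iodocyclopent-2-en-1-one F4. This is ketalised with ethylene glycol and TsOH in benzene under a Dean–Stark trap, a reliable operation for α-halo enones, to 6-iodo-1,4-dioxaspiro[4.4]non-6-ene F5. Ullmann-type C–O coupling of the vinyl iodide with guaiacol 3 (CuI, N,N-dimethylglycine, Cs2CO3, dioxane, 90 °C) should give 7.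

Step 5. Bromide attack at the CH2 of the 2-hydroxyethyl ether is slowed by the β-oxygen, so dealkylation may stall after demethylation or divert to exchange of the hydroxyl for bromide. The fallback removes the two-carbon group by reductive β-elimination instead of substitution; it sets out from 12, isolated after the acid stage, and returns at 13. An Appel reaction (PPh3, I2, imidazole, CH2Cl2) should convert 12 into 1-bromo-3-(2-iodoethoxy)-2-(2-methoxyphenoxy)benzene F6. Zn dust in AcOH/EtOH at reflux (Boord-type fragmentation) then expels ethylene and the aryloxide to give 3-bromo-2-(2-methoxyphenoxy)phenol F3, in which BBr3 has only the methyl ether to cleave, giving 13.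

Further compounds
F1 | step 4 | 3-bromo-2-(2-methoxyphenoxy)benzaldehyde | COc1ccccc1Oc1c(Br)cccc1C=O
F2 | step 4 | 3-bromo-2-(2-methoxyphenoxy)phenyl formate | COc1ccccc1Oc1c(Br)cccc1OC=O
F3 | step 4 | 3-bromo-2-(2-methoxyphenoxy)phenol | COc1ccccc1Oc1c(O)cccc1Br
F4 | step 3 | 2-iodocyclopent-2-en-1-one | O=C1CCC=C1I
F5 | step 3 | 6-iodo-1,4-dioxaspiro[4.4]non-6-ene | IC1=CCCC12OCCO2
F6 | step 5 | 1-bromo-3-(2-iodoethoxy)-2-(2-methoxyphenoxy)benzene | COc1ccccc1Oc1c(Br)cccc1OCCI
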